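**Retrosynthetic overview**
1. The target comes from one neutral hydrogenolysis of a biflavonoid masked with benzyl ethers and benzyl carbonates.
2. Key cut: the biaryl bond C5' (flavanone ring B) to C6'' (apigenin ring A). Both carbons are natively nucleophilic, each being ortho to a phenol OH. The ring B phenol is therefore converted into an O-bound λ3-iodane (an aromatic enolonium/phenoxenium synthon), which C6 of 7,4'-di-O-benzylapigenin attacks.
3. The flavanone half is cut at C2–C1'. A rhodium-catalysed asymmetric 1,4-addition of a 3-benzyloxy-4-hydroxyphenylboronic acid to a 5,7-biscarbonate chromone sets (2S).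
4. The boronic acid comes from 2-(benzyloxy)phenol by para-bromination and borylation. The nucleophile comes from apigenin by selective dibenzylation.
5. All six rings are bought intact. Chromone ring C becomes the chromanone ring in the 1,4-addition, then the two halves are joined, then unmasked.

Assumption: apigenin, 5,7-dihydroxychromone, 2-(benzyloxy)phenol and tetrahydroxydiboron are taken as catalogue chemicals, and the biaryl axis is treated as freely rotating because the target carries no axial descriptor.

**Step 1**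
Reactants: 1 apigenin; 2 benzyl bromide
Product: 3 7-(benzyloxy)-2-[4-(benzyloxy)phenyl]-5-hydroxy-4H-chromen-4-one (7,4'-di-O-benzylapigenin)
Conditions: BnBr (2.1 equiv), K2CO3 (2.2 equiv), DMF, 40 °C
Reagents that add atoms: benzyl bromide, BrCc1ccccc1
Why: Williamson etherification takes the acidic, unchelated 7-OH and 4'-OH, while the 5-OH is locked in a hydrogen bond to C4=O and stays free at this stoichiometry; no stereocentre is involved.

**Step 2**
Reactants: 4 5,7-dihydroxy-4H-chromen-4-one; 5 benzyl chloroformate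
Product: 6 5,7-bis[(benzyloxycarbonyl)oxy]-4H-chromen-4-one
Conditions: CbzCl (2.5 equiv), Et3N (3 equiv), DMAP (10 mol %), CH2Cl2, 0 °C to rt
Reagents that add atoms: benzyl chloroformate, O=C(Cl)OCc1ccccc1
Why: DMAP-catalysed O-acylation caps both ring A phenols as carbonates, which make the chromone a better Michael acceptor, later switch ring A off as a nucleophile, and remain cleavable by hydrogenolysis.

**Step 3**
Reactants: 7 2-(benzyloxy)phenol; 8 N-bromosuccinimide
Product: 9 2-(benzyloxy)-4-bromophenol
Conditions: NBS (1.0 equiv), MeCN, 0 °C to rt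
Reagents that add atoms: N-bromosuccinimide, O=C1CCC(=O)N1Br
Why: In this electrophilic aromatic bromination the free OH is the strongest director and its para position is open, as in the para-bromination of guaiacol.

**Step 4**
Reactants: 9 2-(benzyloxy)-4-bromophenol; 10 tetrahydroxydiboron
Product: 11 [3-(benzyloxy)-4-hydroxyphenyl]boronic acid
Conditions: B2(OH)4 (3 equiv), Pd(OAc)2 (2 mol %), XPhos (4 mol %), KOAc (3 equiv), EtOH, 80 °C; dilute aq. HCl work-up
Reagents that add atoms: tetrahydroxydiboron, OB(O)B(O)O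
Why: Miyaura-type borylation on zerovalent palladium gives the boronic acid directly, and the weak base KOAc tolerates the free phenol and the benzyl ether.

**Step 5**
Reactants: 6 5,7-bis[(benzyloxycarbonyl)oxy]-4H-chromen-4-one; 11 [3-(benzyloxy)-4-hydroxyphenyl]boronic acid
Product: 12 (2S)-2-[3-(benzyloxy)-4-hydroxyphenyl]-5,7-bis[(benzyloxycarbonyl)oxy]chroman-4-one
Conditions: 11 (2 equiv), [Rh(OH)(cod)]2 (1.5 mol %), (S)-MeO-F12-BIPHEP [(S)-(6,6'-dimethoxybiphenyl-2,2'-diyl)bis[bis(3,4,5-trifluorophenyl)phosphine], 3.3 mol %], toluene/H2O 10:1, 25–30 °C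
Reagents that add atoms: none
Why: In this Hayashi–Miyaura asymmetric 1,4-addition the aryl-rhodium species inserts C2=C3 of the chromone from the face left open by the (S)-biaryl bisphosphine (the face that gives (S)-3-arylcyclohexanones, which maps onto 2S here), and the base-free hydroxorhodium conditions spare the carbonates and avoid retro-oxa-Michael racemisation.

**Step 6 (key step)**
Reactants: 12 (2S)-2-[3-(benzyloxy)-4-hydroxyphenyl]-5,7-bis[(benzyloxycarbonyl)oxy]chroman-4-one; 3 7,4'-di-O-benzylapigenin; 13 (diacetoxyiodo)benzene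
Product: 15 (2S)-2-{3-(benzyloxy)-5-[7-(benzyloxy)-2-(4-benzyloxyphenyl)-5-hydroxy-4-oxo-4H-chromen-6-yl]-4-hydroxyphenyl}-5,7-bis[(benzyloxycarbonyl)oxy]chroman-4-one, via acetoxy(phenyl)-λ3-iodanyl aryl ether 14 (not isolated)
Conditions: 3 (3 equiv, excess recovered), PhI(OAc)2 (1.05 equiv, added over 1 h), 1,1,1,3,3,3-hexafluoropropan-2-ol (HFIP)/CH2Cl2 4:1, 0 °C, 2 h
Reagents that add atoms: none
Why: Proposed new method: ligand exchange of the only electron-rich free phenol (4'-OH of 12) on PhI(OAc)2 gives the O-bound λ3-iodane 14, an aromatic enolonium (phenoxenium) equivalent whose natively nucleophilic ortho carbon C5' becomes electrophilic because C–C bond formation is coupled to reductive loss of PhI; of the three activated positions C1' and C3' are substituted, so only attack at C5' can rearomatise, ring A of 12 is switched off by its two carbonates, and the best carbon nucleophile present is C6 of 3 (ortho to its free 5-OH, the site at which 5-hydroxy-7-alkoxyflavones are halogenated, and the only carbon able to reach C5' if that 5-OH also binds to iodine), while HFIP stabilises the cationic species, tames acetate and damps phenol homocoupling; C2 is not involved and no base is present, so 2S is retained; the closest known reaction types are the trivalent-iodine phenol–arene oxidative cross-coupling in fluorinated alcohols (aromatic ring umpolung) and the anodic ortho-coupling of 4-alkylguaiacols with arenes.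

**Step 7**
Reactants: 15 (2S)-protected biflavonoid
Product: 16 (2S)-2-{3,4-dihydroxy-5-[5,7-dihydroxy-2-(4-hydroxyphenyl)-4-oxo-4H-chromen-6-yl]phenyl}-5,7-dihydroxychroman-4-one (target)
Conditions: H2 (1 atm), 10% Pd/C, THF/MeOH 1:1, rt; filtration, chromatography on Sephadex LH-20 (MeOH)
Reagents that add atoms: none
Why: Catalytic hydrogenolysis removes three benzyl ethers and two benzyl carbonates (the latter lose CO2) under neutral conditions, so C2 cannot epimerise by ring opening, and the flavone C2=C3 bond and the chelated aryl ketones are inert at 1 atm and rt.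

**Compound list**
1 | apigenin, 5,7-dihydroxy-2-(4-hydroxyphenyl)-4H-chromen-4-one | O=c1cc(-c2ccc(O)cc2)oc2cc(O)cc(O)c12 | starting material
2 | benzyl bromide | BrCc1ccccc1 | starting material
3 | 7-(benzyloxy)-2-[4-(benzyloxy)phenyl]-5-hydroxy-4H-chromen-4-one | O=c1cc(-c2ccc(OCc3ccccc3)cc2)oc2cc(OCc3ccccc3)cc(O)c12 | intermediate
4 | 5,7-dihydroxy-4H-chromen-4-one | O=c1ccoc2cc(O)cc(O)c12 | starting material
5 | benzyl chloroformate | O=C(Cl)OCc1ccccc1 | starting material
6 | 5,7-bis[(benzyloxycarbonyl)oxy]-4H-chromen-4-one | O=c1ccoc2cc(OC(=O)OCc3ccccc3)cc(OC(=O)OCc3ccccc3)c12 | intermediate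
7 | 2-(benzyloxy)phenol | Oc1ccccc1OCc1ccccc1 | starting material
8 | N-bromosuccinimide | O=C1CCC(=O)N1Br | starting material
9 | 2-(benzyloxy)-4-bromophenol | Oc1ccc(Br)cc1OCc1ccccc1 | intermediate
10 | tetrahydroxydiboron | OB(O)B(O)O | starting material
11 | [3-(benzyloxy)-4-hydroxyphenyl]boronic acid | OB(O)c1ccc(O)c(OCc2ccccc2)c1 | intermediate
12 | (2S)-2-[3-(benzyloxy)-4-hydroxyphenyl]-5,7-bis[(benzyloxycarbonyl)oxy]chroman-4-one | O=C1C[C@@H](c2ccc(O)c(OCc3ccccc3)c2)Oc2cc(OC(=O)OCc3ccccc3)cc(OC(=O)OCc3ccccc3)c21 | intermediate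
13 | (diacetoxyiodo)benzene | CC(=O)OI(OC(C)=O)c1ccccc1 | starting material
14 | acetoxy(phenyl)-λ3-iodanyl ether at O-4' of 12, (2S) | O=C1C[C@@H](c2ccc(OI(OC(C)=O)c3ccccc3)c(OCc3ccccc3)c2)Oc2cc(OC(=O)OCc3ccccc3)cc(OC(=O)OCc3ccccc3)c21 | intermediate
15 | (2S)-2-{3-(benzyloxy)-5-[7-(benzyloxy)-2-(4-benzyloxyphenyl)-5-hydroxy-4-oxo-4H-chromen-6-yl]-4-hydroxyphenyl}-5,7-bis[(benzyloxycarbonyl)oxy]chroman-4-one | O=C1C[C@@H](c2cc(OCc3ccccc3)c(O)c(-c3c(OCc4ccccc4)cc4oc(-c5ccc(OCc6ccccc6)cc5)cc(=O)c4c3O)c2)Oc2cc(OC(=O)OCc3ccccc3)cc(OC(=O)OCc3ccccc3)c21 | intermediate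
16 | (2S)-2-{3,4-dihydroxy-5-[5,7-dihydroxy-2-(4-hydroxyphenyl)-4-oxo-4H-chromen-6-yl]phenyl}-5,7-dihydroxychroman-4-one | O=C1C[C@@H](c2cc(O)c(O)c(-c3c(O)cc4oc(-c5ccc(O)cc5)cc(=O)c4c3O)c2)Oc2cc(O)cc(O)c21 | target

**Step count**
- Total steps: 7.
- Longest linear sequence: 5 (steps 3, 4, 5, 6, 7). Steps 1 and 2 are one-step side branches.

**Three steps most likely to fail**

**Step 6.** The risks are these:
- 5',5'-homocoupling of 12.
- Attack through C8 instead of C6 of 3.
- Loss of H-2 from the oxidised phenol to give a para-quinone methide, which would lead to the flavone or to racemate.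

The fallback sets out from 9 and 3 and comes back at 15. It keeps the polarity-reversed biaryl union but moves it ahead of the stereocentre.
- Bromophenol 9 has no benzylic C–H, no stereocentre and no second flavonoid ring A. It is oxidised with PhI(OAc)2 in HFIP in the presence of excess 3.
- This gives 6-[3-(benzyloxy)-5-bromo-2-hydroxyphenyl]-7-(benzyloxy)-2-[4-(benzyloxy)phenyl]-5-hydroxy-4H-chromen-4-one F1. Any regioisomer is removed at this achiral stage.
- Borylation with B2(OH)4, Pd(OAc)2, XPhos and KOAc in EtOH gives {3-(benzyloxy)-5-[7-(benzyloxy)-2-(4-benzyloxyphenyl)-5-hydroxy-4-oxo-4H-chromen-6-yl]-4-hydroxyphenyl}boronic acid F2.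
- The rhodium-catalysed asymmetric 1,4-addition of step 5, run with 6 in slight excess, then delivers 15. C2 is set only after all oxidative chemistry is over.

**Step 5.** The risks are protodeboronation of the electron-rich free-phenol boronic acid, slow turnover, and erosion of ee through the free 4'-OH.

The fallback sets out from 9 and comes back at 12. It masks the phenol during the carbon–boron and carbon–carbon chemistry.
- Silylation (TBSCl, imidazole, DMF) gives [2-(benzyloxy)-4-bromophenoxy](tert-butyl)dimethylsilane F3.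
- Bromine–lithium exchange and borate trapping (n-BuLi, THF, −78 °C; B(OiPr)3; aq. NH4Cl) give {3-(benzyloxy)-4-[(tert-butyldimethylsilyl)oxy]phenyl}boronic acid F4.
- The same asymmetric 1,4-addition to 6 gives (2S)-2-{3-(benzyloxy)-4-[(tert-butyldimethylsilyl)oxy]phenyl}-5,7-bis[(benzyloxycarbonyl)oxy]chroman-4-one F5.
- Non-basic desilylation (Et3N·3HF, THF, 0 °C) releases 12.

**Step 7.** The risks are incomplete removal of five benzyl-type groups from a poorly soluble polyphenol, partial reduction of the flavone C2=C3 bond, and hydrogenolysis of the benzylic C2–O1 bond.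

The fallback sets out from 15 and comes back at 16. It replaces reduction by Lewis-acid dealkylation.
- BCl3 in excess with pentamethylbenzene as a non-basic benzyl-cation scavenger is used in CH2Cl2 at −78 °C, with a MeOH quench at low temperature.
- This cleaves the benzyl ethers and the benzyl carbonates (the latter with loss of CO2) without hydrogen and without base.
- It makes no new compound F0.

**Further compounds**
F1 | step 6 | 6-[3-(benzyloxy)-5-bromo-2-hydroxyphenyl]-7-(benzyloxy)-2-[4-(benzyloxy)phenyl]-5-hydroxy-4H-chromen-4-one | Oc1c(OCc2ccccc2)cc(Br)cc1-c1c(OCc2ccccc2)cc2oc(-c3ccc(OCc4ccccc4)cc3)cc(=O)c2c1O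
F2 | step 6 | {3-(benzyloxy)-5-[7-(benzyloxy)-2-(4-benzyloxyphenyl)-5-hydroxy-4-oxo-4H-chromen-6-yl]-4-hydroxyphenyl}boronic acid | Oc1c(OCc2ccccc2)cc(B(O)O)cc1-c1c(OCc2ccccc2)cc2oc(-c3ccc(OCc4ccccc4)cc3)cc(=O)c2c1O
F3 | step 5 | [2-(benzyloxy)-4-bromophenoxy](tert-butyl)dimethylsilane | CC(C)(C)[Si](C)(C)Oc1ccc(Br)cc1OCc1ccccc1
F4 | step 5 | {3-(benzyloxy)-4-[(tert-butyldimethylsilyl)oxy]phenyl}boronic acid | CC(C)(C)[Si](C)(C)Oc1ccc(B(O)O)cc1OCc1ccccc1
F5 | step 5 | (2S)-2-{3-(benzyloxy)-4-[(tert-butyldimethylsilyl)oxy]phenyl}-5,7-bis[(benzyloxycarbonyl)oxy]chroman-4-one | O=C1C[C@@H](c2ccc(O[Si](C)(C)C(C)(C)C)c(OCc3ccccc3)c2)Oc2cc(OC(=O)OCc3ccccc3)cc(OC(=O)OCc3ccccc3)c21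
F0 | step 7 | none | none
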